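**Retrosynthetic overview**
- 19 ⇒ E-selective cross-metathesis of the C7-vinyl bicyclic lactone 13 (C1–C8) with the allylic benzoate 18 (side chain C9–C12).
- 13 ⇒ one-flask double ring closure of the acyclic epoxy ester 10: O7 opens the trans-3,4-epoxide 5-exo (inversion at C4) to give the oxolane first, then the C5–OH closes the δ-lactone in the same operation.
- 10 ⇒ matched Sharpless epoxidation of E-allylic alcohol 9 ⇒ Nozaki–Hiyama–Kishi union of aldehyde 5 (C5–C9; C6 and C7 from D-xylose by zinc fragmentation) with iodoalkene 8 (C1–C4).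
- 18 ⇒ Ir-catalysed anti-(benzoyloxy)allylation of acetaldehyde with the acrolein-derived dibenzoate 15, then acetylation.

Atom labels C1–C12 follow the target chain (C1 = lactone carbonyl, C12 = terminal methyl).
Assumption: methyl but-3-ynoate (6) is bought as such; if not, one Fischer esterification of but-3-ynoic acid supplies it.

**Route**

Step 1
Reactants: 1 D-xylose
Product: 2 methyl D-xylofuranoside (α/β mixture)
Conditions: HCl (0.5% in MeOH), 20 °C, 5 h; basic resin
Reagents that add atoms: methanol, CO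
Why: Kinetic Fischer glycosidation gives mainly the furanosides, leaving C2 and C3 of xylose (later C6 and C7) untouched; the anomeric mixture does not matter because C1 becomes an aldehyde in step 4.

Step 2
Reactants: 2 methyl D-xylofuranoside
Product: 3 methyl 5-deoxy-5-iodo-D-xylofuranoside (α/β mixture)
Conditions: PPh3, I2, imidazole, THF, 65 °C
Reagents that add atoms: iodine, II
Why: Garegg–Samuelsson (Appel-type) iodination is selective for the only primary hydroxyl.

Step 3
Reactants: 3 methyl 5-deoxy-5-iodo-D-xylofuranoside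
Product: 4 methyl 5-deoxy-5-iodo-2,3-bis-O-(triethylsilyl)-D-xylofuranoside (α/β mixture)
Conditions: TESCl, imidazole, DMF, 0 to 20 °C
Reagents that add atoms: chlorotriethylsilane, CC[Si](Cl)(CC)CC
Why: Silyl ether formation on the trans-2,3-diol; TES is non-chelating (favours Felkin addition in step 6) and is removed by the mild acid that triggers step 8.

Step 4
Reactants: 4 methyl 5-deoxy-5-iodo-2,3-bis-O-(triethylsilyl)-D-xylofuranoside
Product: 5 (2R,3S)-2,3-bis[(triethylsilyl)oxy]pent-4-enal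
Conditions: Zn (activated), THF/H2O 4:1, ultrasound, 40 °C
Reagents that add atoms: none
Why: Bernet–Vasella reductive fragmentation: zinc inserts into C–I and β-elimination opens the furanoside to the ω-unsaturated aldehyde, carrying C2/C3 of xylose unchanged into C6/C7.

Step 5
Reactants: 6 methyl but-3-ynoate
Product: 8 methyl (3E)-4-iodobut-3-enoate, via alkenylzirconocene chloride 7 (not isolated)
Conditions: Cp2Zr(H)Cl (1.05 equiv), THF, 20 °C; then I2, 0 °C
Reagents that add atoms: iodine, II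
Why: Schwartz hydrozirconation adds Zr–H syn and anti-Markovnikov to the terminal alkyne and iodinolysis goes with retention, giving the E-iodoalkene.

Step 6
Reactants: 5 (2R,3S)-2,3-bis[(triethylsilyl)oxy]pent-4-enal; 8 methyl (3E)-4-iodobut-3-enoate
Product: 9 methyl (3E,5S,6S,7S)-5-hydroxy-6,7-bis[(triethylsilyl)oxy]nona-3,8-dienoate
Conditions: CrCl2 (4 equiv), NiCl2 (1 mol%), DMSO, 20 °C
Reagents that add atoms: none
Why: Nozaki–Hiyama–Kishi alkenylation tolerates the ester and silyl ethers and keeps the E-alkene; Felkin–Anh attack anti to the α-silyloxy group sets C5 as the 5,6-anti (5S) alcohol, with the minor epimer removed by chromatography.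

Step 7
Reactants: 9 methyl (3E,5S,6S,7S)-5-hydroxy-6,7-bis[(triethylsilyl)oxy]nona-3,8-dienoate
Product: 10 methyl 2-[(2R,3R)-3-{(1S,2S,3S)-1-hydroxy-2,3-bis[(triethylsilyl)oxy]pent-4-en-1-yl}oxiran-2-yl]acetate
Conditions: Ti(OiPr)4 (0.3 equiv), D-(−)-DIPT (0.36 equiv), t-BuOOH, 4 Å MS, CH2Cl2, −20 °C
Reagents that add atoms: tert-butyl hydroperoxide, CC(C)(C)OO
Why: Sharpless asymmetric epoxidation in its matched (kinetic-resolution) sense: only the alkene next to the free C5–OH reacts, D-(−)-DIPT gives the 4,5-erythro (3R,4R) trans-epoxide, and any residual C5 epimer is the slow, mismatched substrate.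

Step 8
Reactants: 10 methyl 2-[(2R,3R)-3-{(1S,2S,3S)-1-hydroxy-2,3-bis[(triethylsilyl)oxy]pent-4-en-1-yl}oxiran-2-yl]acetate
Product: 13 (2S,3R,3aR,7R,7aR)-2-ethenyl-3,7-dihydroxyhexahydro-5H-furo[3,2-b]pyran-5-one, via epoxy triol ester 11 (not isolated), via trihydroxy oxolane ester 12 (not isolated)
Conditions: CSA (0.2 equiv), MeOH/CH2Cl2 1:4, 0 to 20 °C; then evaporate, PhMe, 40 °C
Reagents that add atoms: none
Why: Acid-triggered cascade: methanolysis of both TES ethers, Baldwin-favoured 5-exo-tet epoxide opening by O7 with inversion at C4 (preferred over 6-endo attack and over attack by O6), then δ-lactonisation of the C5–OH onto the methyl ester; the epoxide oxygen stays on C3 as the free hydroxyl, so both rings and the C3/C4 configurations are set in one operation.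

Step 9
Reactants: 14 acrolein
Product: 15 prop-2-ene-1,1-diyl dibenzoate
Conditions: Bz2O, H2SO4 (cat.), CH2Cl2, 0 to 20 °C
Reagents that add atoms: benzoic anhydride, O=C(OC(=O)c1ccccc1)c1ccccc1
Why: Acid-catalysed acylal formation (1,1-diacylation of the aldehyde).

Step 10
Reactants: 15 prop-2-ene-1,1-diyl dibenzoate; 16 acetaldehyde
Product: 17 (2R,3S)-2-hydroxypent-4-en-3-yl benzoate
Conditions: [Ir(cod)Cl]2 (2.5 mol%), SEGPHOS (5 mol%, the antipode that gives 2R,3S), 4-chloro-3-nitrobenzoic acid (10 mol%), Cs2CO3 (20 mol%), i-PrOH (2 equiv), THF, 90 °C, sealed tube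
Reagents that add atoms: none
Why: Krische iridium-catalysed transfer-hydrogenative anti-(α-acyloxy)allylation: the (E)-σ-(benzoyloxy)allyl iridium adds to the aldehyde through a chair transition state, giving the anti (erythro) diol monobenzoate with catalyst-controlled absolute configuration.

Step 11
Reactants: 17 (2R,3S)-2-hydroxypent-4-en-3-yl benzoate
Product: 18 (3S,4R)-4-(acetyloxy)pent-1-en-3-yl benzoate
Conditions: Ac2O, pyridine, DMAP (cat.), CH2Cl2, 0 °C
Reagents that add atoms: acetic anhydride, CC(=O)OC(C)=O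
Why: Standard acetylation of the free C11–OH at 0 °C, fast enough to outrun benzoate migration.

Step 12
Reactants: 13 (2S,3R,3aR,7R,7aR)-2-ethenyl-3,7-dihydroxyhexahydro-5H-furo[3,2-b]pyran-5-one; 18 (3S,4R)-4-(acetyloxy)pent-1-en-3-yl benzoate
Product: 19 (1E,3S,4R)-4-(acetyloxy)-1-[(2S,3R,3aR,7R,7aR)-3,7-dihydroxy-5-oxohexahydro-2H-furo[3,2-b]pyran-2-yl]pent-1-en-3-yl benzoate
Conditions: Hoveyda–Grubbs II (10 mol%), 18 (3 equiv), 1,4-benzoquinone (10 mol%), CH2Cl2, 40 °C
Reagents that add atoms: none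
Why: Olefin cross-metathesis with excess of the allylic benzoate gives the cross product as the thermodynamic E-alkene without touching any stereocentre; free hydroxyls, lactone and esters are tolerated.

**Compound list**

1 | D-xylose | O=C[C@H](O)[C@@H](O)[C@H](O)CO | starting material
2 | methyl D-xylofuranoside (α/β, anomeric centre undefined) | COC1[C@H](O)[C@@H](O)[C@@H](CO)O1 | intermediate
3 | methyl 5-deoxy-5-iodo-D-xylofuranoside (α/β) | COC1[C@H](O)[C@@H](O)[C@@H](CI)O1 | intermediate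
4 | methyl 5-deoxy-5-iodo-2,3-bis-O-(triethylsilyl)-D-xylofuranoside (α/β) | COC1[C@H](O[Si](CC)(CC)CC)[C@@H](O[Si](CC)(CC)CC)[C@@H](CI)O1 | intermediate
5 | (2R,3S)-2,3-bis[(triethylsilyl)oxy]pent-4-enal | O=C[C@H](O[Si](CC)(CC)CC)[C@@H](O[Si](CC)(CC)CC)C=C | intermediate
6 | methyl but-3-ynoate | COC(=O)CC#C | starting material
7 | methyl (3E)-4-[chlorobis(cyclopentadienyl)zirconio]but-3-enoate | COC(=O)C/C=C/[Zr](Cl)(C1C=CC=C1)C1C=CC=C1 | intermediate (not isolated)
8 | methyl (3E)-4-iodobut-3-enoate | COC(=O)C/C=C/I | intermediate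
9 | methyl (3E,5S,6S,7S)-5-hydroxy-6,7-bis[(triethylsilyl)oxy]nona-3,8-dienoate | COC(=O)C/C=C/[C@H](O)[C@H](O[Si](CC)(CC)CC)[C@@H](O[Si](CC)(CC)CC)C=C | intermediate
10 | methyl 2-[(2R,3R)-3-{(1S,2S,3S)-1-hydroxy-2,3-bis[(triethylsilyl)oxy]pent-4-en-1-yl}oxiran-2-yl]acetate | COC(=O)C[C@H]1O[C@@H]1[C@H](O)[C@H](O[Si](CC)(CC)CC)[C@@H](O[Si](CC)(CC)CC)C=C | intermediate
11 | methyl 2-{(2R,3R)-3-[(1R,2R,3S)-1,2,3-trihydroxypent-4-en-1-yl]oxiran-2-yl}acetate | COC(=O)C[C@H]1O[C@@H]1[C@H](O)[C@H](O)[C@@H](O)C=C | intermediate (not isolated)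
12 | methyl (3R)-3-[(2R,3R,4S,5S)-5-ethenyl-3,4-dihydroxyoxolan-2-yl]-3-hydroxypropanoate | COC(=O)C[C@@H](O)[C@H]1O[C@@H](C=C)[C@@H](O)[C@H]1O | intermediate (not isolated)
13 | (2S,3R,3aR,7R,7aR)-2-ethenyl-3,7-dihydroxyhexahydro-5H-furo[3,2-b]pyran-5-one | C=C[C@@H]1O[C@H]2[C@H](OC(=O)C[C@H]2O)[C@@H]1O | intermediate
14 | acrolein | C=CC=O | starting material
15 | prop-2-ene-1,1-diyl dibenzoate | C=CC(OC(=O)c1ccccc1)OC(=O)c1ccccc1 | intermediate
16 | acetaldehyde | CC=O | starting material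
17 | (2R,3S)-2-hydroxypent-4-en-3-yl benzoate | C[C@@H](O)[C@H](C=C)OC(=O)c1ccccc1 | intermediate
18 | (3S,4R)-4-(acetyloxy)pent-1-en-3-yl benzoate | CC(=O)O[C@H](C)[C@H](C=C)OC(=O)c1ccccc1 | intermediate
19 | (1E,3S,4R)-4-(acetyloxy)-1-[(2S,3R,3aR,7R,7aR)-3,7-dihydroxy-5-oxohexahydro-2H-furo[3,2-b]pyran-2-yl]pent-1-en-3-yl benzoate (CNP0230210.1) | CC(=O)O[C@H](C)[C@H](/C=C/[C@@H]1O[C@H]2[C@H](OC(=O)C[C@H]2O)[C@@H]1O)OC(=O)c1ccccc1 | target

**Step count**

Total: 12 steps. Longest linear sequence: 8 steps (1, 2, 3, 4, 6, 7, 8, 12; D-xylose to 19).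

**Three steps most likely to fail, with fallbacks**

Step 12 (cross-metathesis of two hindered, allylically oxygenated olefins; low conversion or homodimers are the risk). The fallback sets out from 13 and comes back at 19, replacing metathesis by a chromium-mediated C9–C10 bond formation. TESOTf/2,6-lutidine gives the 3,7-bis-O-triethylsilyl ether of 13 F5. Ozonolysis (O3, then PPh3) gives the C8 aldehyde F6, and Takai iodo-olefination (CrCl2, CHI3) gives the (E)-2-iodoethenyl compound F7. NHK coupling with (2R)-1-oxopropan-2-yl acetate F11 gives the C10 alcohol F8 (Felkin addition, 10S, erythro to C11). F11 is made from commercial (R)-but-3-en-2-ol by acetylation to (2R)-but-3-en-2-yl acetate F10 and ozonolysis. Benzoylation (BzCl, pyridine) gives the bis-O-triethylsilyl ether of 19 F9, and HF·pyridine returns to 19.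

Step 8 (the double ring closure; risks are epoxide solvolysis before O7 is free, or competing attack modes). The fallback sets out from 10 and comes back at 13, closing the two rings in separate operations with O5 blocked by a non-participating group. TBSOTf/2,6-lutidine gives the 5-O-tert-butyldimethylsilyl ether of 10 F3. PPTS/MeOH removes only the two TES groups, and CSA in CH2Cl2 then closes the oxolane alone to give the 5-O-TBS oxolane ester F4, which can be purified and its regiochemistry checked. TBAF/AcOH then liberates 12, which is lactonised separately (CSA, PhMe) to 13.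

Step 6 (Felkin selectivity at C5 may be modest for a syn-α,β-bis(silyloxy) aldehyde). The fallback sets out from 5 and comes back at 9, building the C4–C5 bond with an alkynyl nucleophile, which typically gives the highest Felkin ratios. Ethynylmagnesium bromide (THF, −78 °C) gives (3S,4S,5S)-4,5-bis[(triethylsilyl)oxy]hept-6-en-1-yn-3-ol F1. Hydrozirconation/iodinolysis (Cp2Zr(H)Cl, then I2) gives (1E,3S,4S,5S)-1-iodo-4,5-bis[(triethylsilyl)oxy]hepta-1,6-dien-3-ol F2. Pd(PPh3)4-catalysed Negishi coupling with the Reformatsky reagent BrZnCH2CO2Me installs C1–C2 and returns to 9.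

**Further compounds**

F1 | step 6 | (3S,4S,5S)-4,5-bis[(triethylsilyl)oxy]hept-6-en-1-yn-3-ol | C#C[C@H](O)[C@H](O[Si](CC)(CC)CC)[C@@H](O[Si](CC)(CC)CC)C=C
F2 | step 6 | (1E,3S,4S,5S)-1-iodo-4,5-bis[(triethylsilyl)oxy]hepta-1,6-dien-3-ol | I/C=C/[C@H](O)[C@H](O[Si](CC)(CC)CC)[C@@H](O[Si](CC)(CC)CC)C=C
F3 | step 8 | 5-O-tert-butyldimethylsilyl ether of 10 (silyl on the carbinol next to the oxirane) | COC(=O)C[C@H]1O[C@@H]1[C@H](O[Si](C)(C)C(C)(C)C)[C@H](O[Si](CC)(CC)CC)[C@@H](O[Si](CC)(CC)CC)C=C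
F4 | step 8 | 5-O-TBS oxolane ester (12 with its oxolane 3-OH, chain C5, silylated) | COC(=O)C[C@@H](O)[C@H]1O[C@@H](C=C)[C@@H](O)[C@H]1O[Si](C)(C)C(C)(C)C
F5 | step 12 | 3,7-bis-O-triethylsilyl ether of 13 | C=C[C@@H]1O[C@H]2[C@H](OC(=O)C[C@H]2O[Si](CC)(CC)CC)[C@@H]1O[Si](CC)(CC)CC
F6 | step 12 | C8 aldehyde (2-formyl analogue of F5; same ring configuration) | O=C[C@@H]1O[C@H]2[C@H](OC(=O)C[C@H]2O[Si](CC)(CC)CC)[C@@H]1O[Si](CC)(CC)CC
F7 | step 12 | (E)-2-iodoethenyl analogue of F5 | I/C=C/[C@@H]1O[C@H]2[C@H](OC(=O)C[C@H]2O[Si](CC)(CC)CC)[C@@H]1O[Si](CC)(CC)CC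
F8 | step 12 | C10 alcohol (bis-O-TES ether of 19 lacking the benzoyl group) | CC(=O)O[C@H](C)[C@H](/C=C/[C@@H]1O[C@H]2[C@H](OC(=O)C[C@H]2O[Si](CC)(CC)CC)[C@@H]1O[Si](CC)(CC)CC)O
F9 | step 12 | 3,7-bis-O-triethylsilyl ether of 19 | CC(=O)O[C@H](C)[C@H](/C=C/[C@@H]1O[C@H]2[C@H](OC(=O)C[C@H]2O[Si](CC)(CC)CC)[C@@H]1O[Si](CC)(CC)CC)OC(=O)c1ccccc1
F10 | step 12 | (2R)-but-3-en-2-yl acetate | CC(=O)O[C@H](C)C=C
F11 | step 12 | (2R)-1-oxopropan-2-yl acetate | CC(=O)O[C@H](C)C=O
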